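**Plan**

- Retrosynthesis: C8–OMe is cut back to C8–Br, N–H to N–SO2Ar and C6–OMe to C6–OH; then C4a–C8a and C5–C6 are cut together, which unravels ring A and ring B into a furan and an alkyne.
- Enabling feature: ring A has its C6 oxygen ortho to the naphthyl-bearing C5, and C8a and C4a are bridged by C1–N2–C3–C4 of ring B. A 2-furfurylamine tethered through nitrogen to a naphthyl alkyne gives this pattern: the furan supplies C6, C7, C8, C8a and the C6 oxygen, the alkyne supplies C4a and C5.
- C8 is carried through that step as bromine, not methoxy. A methoxy group at C8 is para to C5 and would steer the intermediate arene oxide to keep its oxygen on C5; the methoxy group is installed last by copper-catalysed exchange.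
- The precursor is cut at the alkyne–naphthyl bond (Sonogashira), at N–S and N–CH2(furyl) (sulfonylation, reductive amination) and at C4–alkyne (acetylide opening of the Boc cyclic sulfamidate of L-alaninol). The iodonaphthalene comes from 2-methoxy-4-methylbenzoic acid by ortho-allylation of its amide and anionic ring closure.
- Forward order: second naphthalene ring (step 3), chain assembly (steps 6 to 10), ring B and ring A in one operation (step 11), then O-methylation, removal of the sulfonyl group and bromide-to-methoxide exchange.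
- The only stereocentre, C3 (S), is the α-carbon of L-alanine; no step makes or breaks a bond at it.

Key step: step 11

Remark: the target string leaves the C5–naphthyl axis undefined, so the route is taken to deliver the (S)-C3 compound as whatever mixture of rotamers about that bond forms; the axis is not controlled.
Remark: compounds 10 (the N-Boc cyclic sulfamidate of L-alaninol) and 14 are taken as purchased materials.

**Route**

Step 1
Reactants: 1 2-methoxy-4-methylbenzoic acid
Product: 3 N,N-diethyl-2-methoxy-4-methylbenzamide, via 2-methoxy-4-methylbenzoyl chloride 2 (not isolated)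
Conditions: (COCl)2, DMF (cat.), CH2Cl2, 0 °C to rt; concentrate; Et2NH (2.5 equiv), CH2Cl2, 0 °C to rt
Reagents that add atoms: oxalyl chloride ClC(=O)C(=O)Cl (chlorine of 2); diethylamine CCNCC
Why: Acid chloride formation followed by N-acylation of a secondary amine is routine and should give the tertiary amide that serves first as directing group and later as internal electrophile.

Step 2
Reactants: 3 N,N-diethyl-2-methoxy-4-methylbenzamide
Product: 6 N,N-diethyl-2-methoxy-4-methyl-6-(prop-2-en-1-yl)benzamide, via ortho-lithiated amide 4 (not isolated), via arylmagnesium bromide 5 (not isolated)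
Conditions: s-BuLi, TMEDA, THF, −78 °C; MgBr2·OEt2, −78 to 0 °C; allyl bromide, 0 °C to rt
Reagents that add atoms: sec-butyllithium CCC(C)[Li] (lithium of 4); magnesium bromide Br[Mg]Br (MgBr of 5); allyl bromide C=CCBr
Why: Directed ortho-metalation: the diethylamide outranks the methoxy group and directs s-BuLi/TMEDA to the only free position ortho to it, and transmetalation to magnesium should allow clean allylation.

Step 3
Reactants: 6 N,N-diethyl-2-methoxy-4-methyl-6-(prop-2-en-1-yl)benzamide
Product: 7 8-methoxy-6-methylnaphthalen-1-ol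
Conditions: LiN(i-Pr)2 (2.5 equiv), THF, −78 °C to rt; aq. NH4Cl
Reagents that add atoms: none
Why: Anionic ring annulation of an ortho-allylbenzamide: deprotonation at the benzylic allylic carbon gives an allyl anion whose terminal carbon attacks the amide carbonyl, and loss of diethylamide followed by enolisation should give the 1-naphthol with the methoxy group peri to the hydroxyl.

Step 4
Reactants: 7 8-methoxy-6-methylnaphthalen-1-ol
Product: 8 4-iodo-8-methoxy-6-methylnaphthalen-1-ol
Conditions: NIS (1.0 equiv), MeCN, 0 °C, dark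
Reagents that add atoms: N-iodosuccinimide O=C1CCC(=O)N1I
Why: Electrophilic aromatic iodination: the free, internally hydrogen-bonded hydroxyl activates its own ring more strongly than the methoxy group activates the other, so attack is expected at the unhindered position para to the hydroxyl.

Step 5
Reactants: 8 4-iodo-8-methoxy-6-methylnaphthalen-1-ol
Product: 9 1-iodo-4,5-dimethoxy-7-methylnaphthalene
Conditions: MeI, K2CO3, DMF, 40 °C
Reagents that add atoms: iodomethane CI
Why: Williamson ether synthesis on the naphthoxide; the aryl iodide is inert to these conditions.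

Step 6
Reactants: 10 tert-butyl (S)-4-methyl-1,2,3-oxathiazolidine-3-carboxylate 2,2-dioxide
Product: 12 tert-butyl (S)-[5-(trimethylsilyl)pent-4-yn-2-yl]carbamate, via lithium N-Boc sulfamate 11 (not isolated)
Conditions: Me3SiC≡CH, n-BuLi, THF, −78 °C; add 10, −78 °C to rt; then 1 M aq. HCl, rt
Reagents that add atoms: trimethylsilylacetylene C#C[Si](C)(C)C; n-butyllithium CCCC[Li] (lithium of 11)
Why: SN2 opening of a cyclic sulfamidate at its primary C–O carbon by a lithium acetylide, followed by mild acid hydrolysis of the N-sulfamate, is a standard route to N-Boc homopropargylamines; the stereocentre is not involved and stays (S).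

Step 7
Reactants: 12 tert-butyl (S)-[5-(trimethylsilyl)pent-4-yn-2-yl]carbamate
Product: 13 (S)-5-(trimethylsilyl)pent-4-yn-2-aminium chloride
Conditions: HCl (4 M in 1,4-dioxane), 0 °C to rt; evaporate
Reagents that add atoms: hydrogen chloride Cl
Why: Acidolytic Boc cleavage; the alkynylsilane is stable to anhydrous HCl and the amine is kept as its non-volatile hydrochloride.

Step 8
Reactants: 13 (S)-5-(trimethylsilyl)pent-4-yn-2-aminium chloride; 14 3-bromofuran-2-carbaldehyde
Product: 16 (S)-N-[(3-bromofuran-2-yl)methyl]-5-(trimethylsilyl)pent-4-yn-2-amine, via N-furfurylidene imine 15 (not isolated)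
Conditions: Et3N (1.0 equiv), NaBH(OAc)3, ClCH2CH2Cl, rt
Reagents that add atoms: none
Why: Reductive amination: the α-branched primary amine condenses with the aldehyde and NaBH(OAc)3 reduces the imine faster than the aldehyde, so mono-alkylation is expected and the furyl bromide and alkynylsilane are untouched.

Step 9
Reactants: 16 (S)-N-[(3-bromofuran-2-yl)methyl]-5-(trimethylsilyl)pent-4-yn-2-amine
Product: 17 (S)-N-[(3-bromofuran-2-yl)methyl]-2-nitro-N-[5-(trimethylsilyl)pent-4-yn-2-yl]benzenesulfonamide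
Conditions: 2-NO2C6H4SO2Cl, Et3N, DMAP (cat.), CH2Cl2, 0 °C to rt
Reagents that add atoms: 2-nitrobenzenesulfonyl chloride O=[N+]([O-])c1ccccc1S(=O)(=O)Cl
Why: N-Sulfonylation of a secondary amine under DMAP catalysis; the 2-nitrobenzenesulfonyl group makes the nitrogen non-basic towards gold and can later be removed with thiolate.

Step 10
Reactants: 17 (S)-N-[(3-bromofuran-2-yl)methyl]-2-nitro-N-[5-(trimethylsilyl)pent-4-yn-2-yl]benzenesulfonamide; 9 1-iodo-4,5-dimethoxy-7-methylnaphthalene
Product: 19 (S)-N-[(3-bromofuran-2-yl)methyl]-N-[5-(4,5-dimethoxy-7-methylnaphthalen-1-yl)pent-4-yn-2-yl]-2-nitrobenzenesulfonamide, via terminal alkyne 18 (not isolated)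
Conditions: K2CO3 (0.3 equiv), MeOH/THF, rt; then 9, Pd(PPh3)2Cl2 (3 mol %), CuI (5 mol %), Et3N, rt
Reagents that add atoms: none
Why: Base-catalysed methanolysis of the alkynylsilane followed in the same pot by Sonogashira coupling; at room temperature palladium inserts into the aryl C–I bond much faster than into the furyl C–Br bond, so the two halides are differentiated.

Step 11
Reactants: 19 (S)-N-[(3-bromofuran-2-yl)methyl]-N-[5-(4,5-dimethoxy-7-methylnaphthalen-1-yl)pent-4-yn-2-yl]-2-nitrobenzenesulfonamide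
Product: 21 (S)-8-bromo-5-(4,5-dimethoxy-7-methylnaphthalen-1-yl)-3-methyl-2-(2-nitrophenylsulfonyl)-1,2,3,4-tetrahydroisoquinolin-6-ol, via arene oxide 20 (not isolated)
Conditions: (IPr)AuNTf2 (5 mol %; IPr = 1,3-bis(2,6-diisopropylphenyl)imidazol-2-ylidene), ClCH2CH2Cl, 25 to 60 °C
Reagents that add atoms: none
Why: Proposed new method: the cationic gold catalyst activates the alkyne, furan C2 attacks the tether-side alkyne carbon in a 6-exo-dig closure of ring B (C4a–C8a), and the resulting cyclopropyl gold carbenoid opens the furan to a (Z)-dienal carrying a naphthyl-stabilised gold carbene at C5. The aldehyde oxygen adds to the carbene to give an oxepine, whose six-electron disrotatory electrocyclisation closes ring A (C5–C6) as arene oxide 20. The closest known reaction type is the gold-catalysed furan–yne phenol synthesis of terminal alkynes with alkyl-substituted or unsubstituted furans, which gives hydroxylated isoindolines and tetrahydroisoquinolines; an internal aryl alkyne combined with a 3-halofuran has not been shown. No stereocentre is formed, C3 is untouched and the biaryl axis is left uncontrolled. The step needs exo attack at the alkyl-bearing alkyne carbon, which the four-atom sulfonamide tether and the aryl stabilisation of the carbene at C5 favour, and it needs the arene oxide to break its C5–O bond so that oxygen stays on C6 and the C6 hydrogen is lost. That opening is secured by the tertiary, naphthyl-bearing C5 and by carrying C8 as bromide: a methoxy group at C8, para to C5, would instead stabilise the cation from C6–O cleavage and send the naphthyl group to C6 by a 1,2-shift.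

Step 12
Reactants: 21 (S)-8-bromo-5-(4,5-dimethoxy-7-methylnaphthalen-1-yl)-3-methyl-2-(2-nitrophenylsulfonyl)-1,2,3,4-tetrahydroisoquinolin-6-ol
Product: 22 (S)-8-bromo-5-(4,5-dimethoxy-7-methylnaphthalen-1-yl)-6-methoxy-3-methyl-2-(2-nitrophenylsulfonyl)-1,2,3,4-tetrahydroisoquinoline
Conditions: MeI, K2CO3, DMF, rt
Reagents that add atoms: iodomethane CI
Why: Williamson ether synthesis; the C6 phenol is the only acidic site and the sulfonamide, aryl bromide and biaryl are inert.

Step 13
Reactants: 22 (S)-8-bromo-5-(4,5-dimethoxy-7-methylnaphthalen-1-yl)-6-methoxy-3-methyl-2-(2-nitrophenylsulfonyl)-1,2,3,4-tetrahydroisoquinoline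
Product: 23 (S)-8-bromo-5-(4,5-dimethoxy-7-methylnaphthalen-1-yl)-6-methoxy-3-methyl-1,2,3,4-tetrahydroisoquinoline
Conditions: PhSH, K2CO3, DMF, rt
Reagents that add atoms: none
Why: Fukuyama deprotection: thiophenolate adds to the nitroarene (Meisenheimer complex) and the amine is released with loss of SO2 under conditions that leave the unactivated aryl bromide alone.

Step 14
Reactants: 23 (S)-8-bromo-5-(4,5-dimethoxy-7-methylnaphthalen-1-yl)-6-methoxy-3-methyl-1,2,3,4-tetrahydroisoquinoline
Product: 24 (S)-5-(4,5-dimethoxy-7-methylnaphthalen-1-yl)-6,8-dimethoxy-3-methyl-1,2,3,4-tetrahydroisoquinoline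
Conditions: NaOMe, CuI (20 mol %), MeOH/DMF, 110 °C, sealed tube, argon
Reagents that add atoms: sodium methoxide C[O-].[Na+]
Why: Copper-catalysed Ullmann-type methoxylation of an aryl bromide with sodium methoxide; the neighbouring benzylic amine can assist copper insertion and C3 carries no acidic hydrogen, so its configuration should hold.

**Compound list**

1 | 2-methoxy-4-methylbenzoic acid | COc1cc(C)ccc1C(=O)O | starting material
2 | 2-methoxy-4-methylbenzoyl chloride | COc1cc(C)ccc1C(=O)Cl | intermediate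
3 | N,N-diethyl-2-methoxy-4-methylbenzamide | CCN(CC)C(=O)c1ccc(C)cc1OC | intermediate
4 | N,N-diethyl-2-lithio-6-methoxy-4-methylbenzamide | [Li]c1cc(C)cc(OC)c1C(=O)N(CC)CC | intermediate
5 | [2-(diethylcarbamoyl)-3-methoxy-5-methylphenyl]magnesium bromide | Br[Mg]c1cc(C)cc(OC)c1C(=O)N(CC)CC | intermediate
6 | N,N-diethyl-2-methoxy-4-methyl-6-(prop-2-en-1-yl)benzamide | C=CCc1cc(C)cc(OC)c1C(=O)N(CC)CC | intermediate
7 | 8-methoxy-6-methylnaphthalen-1-ol | COc1cc(C)cc2cccc(O)c12 | intermediate
8 | 4-iodo-8-methoxy-6-methylnaphthalen-1-ol | COc1cc(C)cc2c(I)ccc(O)c12 | intermediate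
9 | 1-iodo-4,5-dimethoxy-7-methylnaphthalene | COc1ccc(I)c2cc(C)cc(OC)c12 | intermediate
10 | tert-butyl (S)-4-methyl-1,2,3-oxathiazolidine-3-carboxylate 2,2-dioxide | C[C@H]1COS(=O)(=O)N1C(=O)OC(C)(C)C | starting material
11 | lithium (S)-N-(tert-butoxycarbonyl)-N-[5-(trimethylsilyl)pent-4-yn-2-yl]sulfamate | C[C@H](N(C(=O)OC(C)(C)C)S(=O)(=O)[O-])CC#C[Si](C)(C)C.[Li+] | intermediate
12 | tert-butyl (S)-[5-(trimethylsilyl)pent-4-yn-2-yl]carbamate | C[C@H](NC(=O)OC(C)(C)C)CC#C[Si](C)(C)C | intermediate
13 | (S)-5-(trimethylsilyl)pent-4-yn-2-aminium chloride | C[C@H]([NH3+])CC#C[Si](C)(C)C.[Cl-] | intermediate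
14 | 3-bromofuran-2-carbaldehyde | O=Cc1occc1Br | starting material
15 | (S,E)-N-[(3-bromofuran-2-yl)methylidene]-5-(trimethylsilyl)pent-4-yn-2-amine | C[C@H](/N=C/c1occc1Br)CC#C[Si](C)(C)C | intermediate
16 | (S)-N-[(3-bromofuran-2-yl)methyl]-5-(trimethylsilyl)pent-4-yn-2-amine | C[C@H](NCc1occc1Br)CC#C[Si](C)(C)C | intermediate
17 | (S)-N-[(3-bromofuran-2-yl)methyl]-2-nitro-N-[5-(trimethylsilyl)pent-4-yn-2-yl]benzenesulfonamide | C[C@H](N(Cc1occc1Br)S(=O)(=O)c1ccccc1[N+](=O)[O-])CC#C[Si](C)(C)C | intermediate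
18 | (S)-N-[(3-bromofuran-2-yl)methyl]-2-nitro-N-(pent-4-yn-2-yl)benzenesulfonamide | C[C@H](N(Cc1occc1Br)S(=O)(=O)c1ccccc1[N+](=O)[O-])CC#C | intermediate
19 | (S)-N-[(3-bromofuran-2-yl)methyl]-N-[5-(4,5-dimethoxy-7-methylnaphthalen-1-yl)pent-4-yn-2-yl]-2-nitrobenzenesulfonamide | C[C@H](N(Cc1occc1Br)S(=O)(=O)c1ccccc1[N+](=O)[O-])CC#Cc1ccc(OC)c2c(OC)cc(C)cc12 | intermediate
20 | (3S)-8-bromo-5-(4,5-dimethoxy-7-methylnaphthalen-1-yl)-5,6-epoxy-3-methyl-2-(2-nitrophenylsulfonyl)-1,2,3,4,5,6-hexahydroisoquinoline (arene oxide of 21, epoxide face not controlled) | BrC1=CC2OC2(c2ccc(OC)c3c(OC)cc(C)cc23)C2=C1CN(S(=O)(=O)c1ccccc1[N+](=O)[O-])[C@@H](C)C2 | intermediate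
21 | (S)-8-bromo-5-(4,5-dimethoxy-7-methylnaphthalen-1-yl)-3-methyl-2-(2-nitrophenylsulfonyl)-1,2,3,4-tetrahydroisoquinolin-6-ol | Brc1cc(O)c(-c2ccc(OC)c3c(OC)cc(C)cc23)c2c1CN(S(=O)(=O)c1ccccc1[N+](=O)[O-])[C@@H](C)C2 | intermediate
22 | (S)-8-bromo-5-(4,5-dimethoxy-7-methylnaphthalen-1-yl)-6-methoxy-3-methyl-2-(2-nitrophenylsulfonyl)-1,2,3,4-tetrahydroisoquinoline | Brc1cc(OC)c(-c2ccc(OC)c3c(OC)cc(C)cc23)c2c1CN(S(=O)(=O)c1ccccc1[N+](=O)[O-])[C@@H](C)C2 | intermediate
23 | (S)-8-bromo-5-(4,5-dimethoxy-7-methylnaphthalen-1-yl)-6-methoxy-3-methyl-1,2,3,4-tetrahydroisoquinoline | Brc1cc(OC)c(-c2ccc(OC)c3c(OC)cc(C)cc23)c2c1CN[C@@H](C)C2 | intermediate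
24 | (S)-5-(4,5-dimethoxy-7-methylnaphthalen-1-yl)-6,8-dimethoxy-3-methyl-1,2,3,4-tetrahydroisoquinoline | COc1cc(OC)c(-c2ccc(OC)c3c(OC)cc(C)cc23)c2c1CN[C@@H](C)C2 | target

**Step count**

Total: 14 steps. Longest linear sequence: 10 steps (steps 1 to 5, then 10 to 14, from 2-methoxy-4-methylbenzoic acid). The amine branch (steps 6 to 9) joins at step 10.

**Steps most likely to fail**

Step 11. Three processes may defeat it: the furan may add to the aryl-bearing alkyne carbon (7-endo closure); the bromofuran may be too weak a nucleophile for turnover; or the arene oxide may break its C6–O bond, after which the naphthyl group migrates to C6. The fallback uses known chemistry, sets out from 10 and 9 and returns at 24. Ring B is closed by a Pictet–Spengler reaction and the biaryl bond is made by Suzuki–Miyaura coupling. Sulfamidate 10 would be opened with 3,5-(MeO)2C6H3MgBr and catalytic CuI and worked up with aqueous acid to give tert-butyl (S)-[1-(3,5-dimethoxyphenyl)propan-2-yl]carbamate F1. HCl in dioxane gives (S)-1-(3,5-dimethoxyphenyl)propan-2-aminium chloride F2, and aqueous formaldehyde at 60 °C should close the ring to (S)-6,8-dimethoxy-3-methyl-1,2,3,4-tetrahydroisoquinoline F3. Boc2O gives tert-butyl (S)-6,8-dimethoxy-3-methyl-3,4-dihydroisoquinoline-2(1H)-carboxylate F4. NBS should brominate F4 at C5, ortho and para to the two methoxy groups, to give tert-butyl (S)-5-bromo-6,8-dimethoxy-3-methyl-3,4-dihydroisoquinoline-2(1H)-carboxylate F5. Iodide 9 is converted with B2pin2, Pd(dppf)Cl2 and KOAc into 2-(4,5-dimethoxy-7-methylnaphthalen-1-yl)-4,4,5,5-tetramethyl-1,3,2-dioxaborolane F6. Coupling of F5 and F6 with Pd(OAc)2, SPhos and K3PO4 in toluene/water gives tert-butyl (S)-5-(4,5-dimethoxy-7-methylnaphthalen-1-yl)-6,8-dimethoxy-3-methyl-3,4-dihydroisoquinoline-2(1H)-carboxylate F7, and HCl in dioxane then frees 24.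

Step 14. Reductive loss of bromine, copper-mediated oxidation at C1 or N-arylation of the free amine may compete with methoxide transfer. The fallback sets out from 22 and returns at 24, and replaces C–O coupling by borylation and oxidation while nitrogen is still protected. Miyaura borylation (B2pin2, Pd(dppf)Cl2, KOAc, dioxane, 90 °C) gives (S)-5-(4,5-dimethoxy-7-methylnaphthalen-1-yl)-6-methoxy-3-methyl-2-(2-nitrophenylsulfonyl)-8-(4,4,5,5-tetramethyl-1,3,2-dioxaborolan-2-yl)-1,2,3,4-tetrahydroisoquinoline F8. Oxidation with NaBO3·4H2O in THF/water gives (S)-5-(4,5-dimethoxy-7-methylnaphthalen-1-yl)-6-methoxy-3-methyl-2-(2-nitrophenylsulfonyl)-1,2,3,4-tetrahydroisoquinolin-8-ol F9. MeI and K2CO3 give (S)-5-(4,5-dimethoxy-7-methylnaphthalen-1-yl)-6,8-dimethoxy-3-methyl-2-(2-nitrophenylsulfonyl)-1,2,3,4-tetrahydroisoquinoline F10, and PhSH with K2CO3 then gives 24.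

Step 4. Iodine may enter ortho to the hydroxyl or on the methoxy-bearing ring, or the iodinating agent may oxidise the electron-rich naphthol. The fallback sets out from 7 and returns at 9, uses bromine as a placeholder and never handles an iodonaphthol. NBS in MeCN at 0 °C should give 4-bromo-8-methoxy-6-methylnaphthalen-1-ol F11. MeI and K2CO3 give 1-bromo-4,5-dimethoxy-7-methylnaphthalene F12. A copper-catalysed aromatic Finkelstein reaction (CuI, NaI, trans-N,N'-dimethylcyclohexane-1,2-diamine, dioxane, 110 °C) converts F12 into 9.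

**Further compounds**

F1 | step 11 | tert-butyl (S)-[1-(3,5-dimethoxyphenyl)propan-2-yl]carbamate | C[C@H](NC(=O)OC(C)(C)C)Cc1cc(OC)cc(OC)c1
F2 | step 11 | (S)-1-(3,5-dimethoxyphenyl)propan-2-aminium chloride | C[C@H]([NH3+])Cc1cc(OC)cc(OC)c1.[Cl-]
F3 | step 11 | (S)-6,8-dimethoxy-3-methyl-1,2,3,4-tetrahydroisoquinoline | COc1cc(OC)cc2c1CN[C@@H](C)C2
F4 | step 11 | tert-butyl (S)-6,8-dimethoxy-3-methyl-3,4-dihydroisoquinoline-2(1H)-carboxylate | COc1cc(OC)cc2c1CN(C(=O)OC(C)(C)C)[C@@H](C)C2
F5 | step 11 | tert-butyl (S)-5-bromo-6,8-dimethoxy-3-methyl-3,4-dihydroisoquinoline-2(1H)-carboxylate | COc1cc(OC)c(Br)c2c1CN(C(=O)OC(C)(C)C)[C@@H](C)C2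
F6 | step 11 | 2-(4,5-dimethoxy-7-methylnaphthalen-1-yl)-4,4,5,5-tetramethyl-1,3,2-dioxaborolane | COc1ccc(B2OC(C)(C)C(C)(C)O2)c2cc(C)cc(OC)c12
F7 | step 11 | tert-butyl (S)-5-(4,5-dimethoxy-7-methylnaphthalen-1-yl)-6,8-dimethoxy-3-methyl-3,4-dihydroisoquinoline-2(1H)-carboxylate | COc1cc(OC)c(-c2ccc(OC)c3c(OC)cc(C)cc23)c2c1CN(C(=O)OC(C)(C)C)[C@@H](C)C2
F8 | step 14 | (S)-5-(4,5-dimethoxy-7-methylnaphthalen-1-yl)-6-methoxy-3-methyl-2-(2-nitrophenylsulfonyl)-8-(4,4,5,5-tetramethyl-1,3,2-dioxaborolan-2-yl)-1,2,3,4-tetrahydroisoquinoline | CC1(C)OB(OC1(C)C)c1cc(OC)c(-c2ccc(OC)c3c(OC)cc(C)cc23)c2c1CN(S(=O)(=O)c1ccccc1[N+](=O)[O-])[C@@H](C)C2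
F9 | step 14 | (S)-5-(4,5-dimethoxy-7-methylnaphthalen-1-yl)-6-methoxy-3-methyl-2-(2-nitrophenylsulfonyl)-1,2,3,4-tetrahydroisoquinolin-8-ol | Oc1cc(OC)c(-c2ccc(OC)c3c(OC)cc(C)cc23)c2c1CN(S(=O)(=O)c1ccccc1[N+](=O)[O-])[C@@H](C)C2
F10 | step 14 | (S)-5-(4,5-dimethoxy-7-methylnaphthalen-1-yl)-6,8-dimethoxy-3-methyl-2-(2-nitrophenylsulfonyl)-1,2,3,4-tetrahydroisoquinoline | COc1cc(OC)c(-c2ccc(OC)c3c(OC)cc(C)cc23)c2c1CN(S(=O)(=O)c1ccccc1[N+](=O)[O-])[C@@H](C)C2
F11 | step 4 | 4-bromo-8-methoxy-6-methylnaphthalen-1-ol | COc1cc(C)cc2c(Br)ccc(O)c12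
F12 | step 4 | 1-bromo-4,5-dimethoxy-7-methylnaphthalene | COc1ccc(Br)c2cc(C)cc(OC)c12
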